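The ketone is cut between its carbonyl carbon and the syringyl ring carbon para to the phenol. That carbonyl carbon, on oxolane C4, stands 1,4 to the oxygen of the C3 hydroxymethyl group, so the acyl partner is stored as a temporary cis-fused γ-lactone, a (1R,5R,6S)-6-aryl-3,7-dioxabicyclo[3.3.0]octan-2-one. The symmetric syringyl ring enters as the 4-lithio derivative of silylated 2,6-dimethoxyphenol. One operation forms the aryl ketone, stops at the ketone level through a bicyclic lithium hemiketalate and frees the primary alcohol. The lactone comes from (5R)-5-menthyloxy-2(5H)-furanone by tandem conjugate addition/aldol. Base epimerisation α to the new ketone then gives the all-trans oxolane.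

Key step: step 7

Assumption: (5R)-5-(l-menthyloxy)-2(5H)-furanone 4 is taken as a purchasable crystalline building block; its acetal centre is the only source of absolute configuration in the route.

Step 1
Reactants: 1 vanillin
Product: 2 3-methoxy-4-(triisopropylsilyloxy)benzaldehyde
Conditions: TIPSCl, imidazole, DMF, 0 °C to rt
Reagents that add atoms: triisopropylsilyl chloride, CC(C)[Si](Cl)(C(C)C)C(C)C
Why: Imidazole-promoted silylation of the phenol removes the acidic proton for the carbanion, hydride and organolithium steps, and the bulky TIPS aryl ether should survive LiAlH4 and mild acid while keeping the para oxygen donating for the benzylic ionisation in step 4.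

Step 2
Reactants: 3 tris(methylsulfanyl)methane; 4 (5R)-5-[(1R,2S,5R)-menthyloxy]furan-2(5H)-one; 2 3-methoxy-4-(triisopropylsilyloxy)benzaldehyde
Product: 7 (3S,4R,5R)-3-{hydroxy[3-methoxy-4-(triisopropylsilyloxy)phenyl]methyl}-5-[(1R,2S,5R)-menthyloxy]-4-[tris(methylsulfanyl)methyl]oxolan-2-one (both carbinol epimers), via tris(methylsulfanyl)methyllithium 5 (not isolated), via lithium enolate 6 (not isolated)
Conditions: 3, n-BuLi, THF, −78 °C; then 4, −78 °C; then 2, −78 °C; AcOH quench at −78 °C
Reagents that add atoms: none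
Why: Tandem Michael addition/aldol on a γ-alkoxybutenolide: the soft, hindered carboxyl-anion equivalent 5 should add 1,4 anti to the menthyloxy group (C4 = R), and enolate 6 should take up aldehyde 2 anti to the new C4 substituent (C3 = S, the one centre that is carried unchanged to the target), while the carbinol centre forms as a mixture that step 4 erases.

Step 3
Reactants: 7 aldol adduct lactone
Product: 8 (2R,3R)-2-{hydroxy[3-methoxy-4-(triisopropylsilyloxy)phenyl]methyl}-3-[tris(methylsulfanyl)methyl]butane-1,4-diol (both carbinol epimers)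
Conditions: LiAlH4, THF, 0 °C to rt; Fieser work-up
Reagents that add atoms: none
Why: Hydride reduction of the lactone acetal (a pseudo-ester): the lactone carbonyl is reduced, the hemiacetal collapses with loss of menthol and the freed aldehyde is reduced, so both ring carbons end as CH2OH, while the trithioorthoester, the aryl silyl ether and both stereocentres should be untouched.

Step 4
Reactants: 8 triol
Product: 9 {(2S,3R,4R)-2-[3-methoxy-4-(triisopropylsilyloxy)phenyl]-4-[tris(methylsulfanyl)methyl]oxolan-3-yl}methanol
Conditions: CSA (cat.), CH2Cl2, 0 °C to rt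
Reagents that add atoms: none
Why: Acid-catalysed SN1 cyclodehydration (5-exo capture of the para-silyloxybenzylic cation): only the hydroxyl three carbons away can close a five-membered ring (the other would give an oxetane), reversible ionisation should place the aryl group trans to the neighbouring hydroxymethyl group (C2 = S) from either carbinol epimer, and the change of ring membership at C3 puts CH2OH and C(SMe)3 cis.

Step 5
Reactants: 9 oxolane trithioorthoester
Product: 10 (1R,5R,6S)-6-[3-methoxy-4-(triisopropylsilyloxy)phenyl]-3,7-dioxabicyclo[3.3.0]octan-2-one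
Conditions: HgCl2, CaCO3, MeCN/H2O 4:1, rt
Reagents that add atoms: water, O
Why: Thiophilic unmasking of the trithioorthoester with neighbouring-group capture: Hg(II)-assisted loss of MeS gives a dithio-stabilised carbenium ion that the cis hydroxymethyl group traps (5-exo), and hydrolysis of the S,S,O-orthoester should give the cis-fused γ-lactone directly, with CaCO3 buffering HCl so that the benzylic ether, the silyl ether and all stereocentres are preserved.

Step 6
Reactants: 11 4-bromo-2,6-dimethoxyphenol
Product: 12 (4-bromo-2,6-dimethoxyphenoxy)(tert-butyl)dimethylsilane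
Conditions: TBSCl, imidazole, DMF, rt
Reagents that add atoms: tert-butyldimethylsilyl chloride, CC(C)(C)[Si](C)(C)Cl
Why: Standard silylation of the hindered phenol removes the acidic proton so that bromine–lithium exchange can give a clean aryllithium, and the TBS ether is cleaved together with the TIPS group at the end.

Step 7
Reactants: 12 (4-bromo-2,6-dimethoxyphenoxy)(tert-butyl)dimethylsilane; 10 bicyclic lactone
Product: 15 [(2S,3R,4R)-3-(hydroxymethyl)-2-(3-methoxy-4-triisopropylsilyloxyphenyl)oxolan-4-yl][4-(tert-butyldimethylsilyloxy)-3,5-dimethoxyphenyl]methanone, via aryllithium 13 (not isolated), via lithium hemiketalate 14 (not isolated)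
Conditions: 12 (1.3 equiv), n-BuLi, THF, −78 °C; then 10, −78 °C; AcOH/THF quench at −78 °C
Reagents that add atoms: none
Why: Bromine–lithium exchange on 12 gives aryllithium 13, whose carbanionic carbon (para to the silyloxy group, the only halogenated site of the symmetric ring) adds to the lactone carbonyl of 10 from the convex face of the cis-fused bicycle; the bicyclic lithium hemiketalate 14 should not collapse at −78 °C, so no ketone meets a second equivalent of 13, and the cold quench releases γ-hydroxy ketone 15, expected in equilibrium with its cyclic hemiketal. The closest known reaction type is the mono-addition of aryllithium or aryl Grignard reagents to γ-lactones and furofuranone lactones to give lactols or hydroxy ketones. No ring is closed; the temporary lactone ring is opened, which is what frees the C3 hydroxymethyl group without any protecting group. No lasting stereocentre is formed (the hemiketal carbon is lost on opening), and oxolane C2, C3 and C4 are carried over from 10, C4 still cis to the hydroxymethyl group. The step needs mono-addition over double addition and addition over α-deprotonation of the lactone: the stable tetrahedral intermediate, the low temperature, the small excess of 13 and the cold quench should secure the first, the high carbonyl reactivity of the γ-lactone the second.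

Step 8
Reactants: 15 cis keto alcohol
Product: 17 target CNP0169680.1 [(2S,3R,4S)-2-(4-hydroxy-3-methoxyphenyl)-3-(hydroxymethyl)oxolan-4-yl](4-hydroxy-3,5-dimethoxyphenyl)methanone, via all-trans bis-silyl ketone 16 (not isolated)
Conditions: DBU (0.3 equiv), THF, rt; then AcOH, TBAF, 0 °C
Reagents that add atoms: none
Why: Base-mediated epimerisation through the enolate followed by fluoride desilylation: DBU should equilibrate the centre α to the aryl ketone to the arrangement trans to the C3 hydroxymethyl group (C4 becomes S), the trans isomer cannot close to a hemiketal and should therefore accumulate as the open ketone, and acetic-acid-buffered TBAF then cleaves both aryl silyl ethers without further enolisation, C2 and C3 being non-acidic and fixed.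

Compound list

1 | vanillin | COc1cc(C=O)ccc1O | starting material
2 | 3-methoxy-4-(triisopropylsilyloxy)benzaldehyde | COc1cc(C=O)ccc1O[Si](C(C)C)(C(C)C)C(C)C | intermediate
3 | tris(methylsulfanyl)methane | CSC(SC)SC | starting material
4 | (5R)-5-[(1R,2S,5R)-menthyloxy]furan-2(5H)-one | O=C1C=C[C@H](O[C@@H]2C[C@H](C)CC[C@H]2C(C)C)O1 | starting material
5 | tris(methylsulfanyl)methyllithium (formed in the flask) | [Li]C(SC)(SC)SC | intermediate
6 | lithium enolate of the (4R,5R) 1,4-adduct (formed in the flask) | [Li+].[O-]C1=C[C@@H](C(SC)(SC)SC)[C@H](O[C@@H]2C[C@H](C)CC[C@H]2C(C)C)O1 | intermediate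
7 | (3S,4R,5R)-3-{hydroxy[3-methoxy-4-(triisopropylsilyloxy)phenyl]methyl}-5-[(1R,2S,5R)-menthyloxy]-4-[tris(methylsulfanyl)methyl]oxolan-2-one, carbinol epimers | O=C1[C@H](C(O)c2ccc(O[Si](C(C)C)(C(C)C)C(C)C)c(OC)c2)[C@@H](C(SC)(SC)SC)[C@H](O[C@@H]3C[C@H](C)CC[C@H]3C(C)C)O1 | intermediate
8 | (2R,3R)-2-{hydroxy[3-methoxy-4-(triisopropylsilyloxy)phenyl]methyl}-3-[tris(methylsulfanyl)methyl]butane-1,4-diol, carbinol epimers | OC[C@H](C(O)c1ccc(O[Si](C(C)C)(C(C)C)C(C)C)c(OC)c1)[C@@H](C(SC)(SC)SC)CO | intermediate
9 | {(2S,3R,4R)-2-[3-methoxy-4-(triisopropylsilyloxy)phenyl]-4-[tris(methylsulfanyl)methyl]oxolan-3-yl}methanol | OC[C@@H]1[C@@H](c2ccc(O[Si](C(C)C)(C(C)C)C(C)C)c(OC)c2)OC[C@@H]1C(SC)(SC)SC | intermediate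
10 | (1R,5R,6S)-6-[3-methoxy-4-(triisopropylsilyloxy)phenyl]-3,7-dioxabicyclo[3.3.0]octan-2-one | O=C1OC[C@@H]2[C@@H](c3ccc(O[Si](C(C)C)(C(C)C)C(C)C)c(OC)c3)OC[C@@H]21 | intermediate
11 | 4-bromo-2,6-dimethoxyphenol | COc1cc(Br)cc(OC)c1O | starting material
12 | (4-bromo-2,6-dimethoxyphenoxy)(tert-butyl)dimethylsilane | COc1cc(Br)cc(OC)c1O[Si](C)(C)C(C)(C)C | intermediate
13 | [4-(tert-butyldimethylsilyloxy)-3,5-dimethoxyphenyl]lithium (formed in the flask) | COc1cc([Li])cc(OC)c1O[Si](C)(C)C(C)(C)C | intermediate
14 | lithium hemiketalate from convex-face addition of 13 to 10 (formed in the flask) | [Li+].[O-][C@]1(c2cc(OC)c(O[Si](C)(C)C(C)(C)C)c(OC)c2)OC[C@@H]2[C@@H](c3ccc(O[Si](C(C)C)(C(C)C)C(C)C)c(OC)c3)OC[C@@H]21 | intermediate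
15 | [(2S,3R,4R)-3-(hydroxymethyl)-2-(3-methoxy-4-triisopropylsilyloxyphenyl)oxolan-4-yl][4-(tert-butyldimethylsilyloxy)-3,5-dimethoxyphenyl]methanone (open form of the keto alcohol/hemiketal pair) | COc1cc([C@H]2OC[C@H](C(=O)c3cc(OC)c(O[Si](C)(C)C(C)(C)C)c(OC)c3)[C@@H]2CO)ccc1O[Si](C(C)C)(C(C)C)C(C)C | intermediate
16 | [(2S,3R,4S)-3-(hydroxymethyl)-2-(3-methoxy-4-triisopropylsilyloxyphenyl)oxolan-4-yl][4-(tert-butyldimethylsilyloxy)-3,5-dimethoxyphenyl]methanone (formed in the flask) | COc1cc([C@H]2OC[C@@H](C(=O)c3cc(OC)c(O[Si](C)(C)C(C)(C)C)c(OC)c3)[C@@H]2CO)ccc1O[Si](C(C)C)(C(C)C)C(C)C | intermediate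
17 | [(2S,3R,4S)-2-(4-hydroxy-3-methoxyphenyl)-3-(hydroxymethyl)oxolan-4-yl](4-hydroxy-3,5-dimethoxyphenyl)methanone, CNP0169680.1 | COc1cc([C@H]2OC[C@@H](C(=O)c3cc(OC)c(O)c(OC)c3)[C@@H]2CO)ccc1O | target

Total step count: 8. Longest linear sequence: 7 (steps 1, 2, 3, 4, 5, 7, 8).

Steps most likely to fail

Step 7. The basic aryllithium may deprotonate the lactone α to its carbonyl instead of adding, or the hemiketalate may open early and take up a second aryl group. The fallback sets out from lactone 10 and forms the same bond at the aldehyde oxidation level. DIBAL-H in CH2Cl2 at −78 °C should reduce 10 to the samin-type lactol F1. The Grignard reagent made from 12 with magnesium in THF (about 3 equiv, 0 °C) should add to the open hydroxy aldehyde form of the lactol and give the diol F2 as a carbinol mixture. Activated MnO2 in CH2Cl2 should then oxidise only the electron-rich benzylic alcohol, and the route is rejoined at 15.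

Step 8. The epimerisation may stall because the cis isomer is held as its cyclic hemiketal, or the base may open the oxolane by β-elimination of the ring oxygen and scramble C2. The fallback sets out from 15. TBSCl/imidazole should silylate the primary hydroxyl of the open form and so remove the hemiketal pathway, giving the cis tris-silyl ketone F3. DBU in toluene should epimerise this to the all-trans tris-silyl ketone F4, which can be isolated and checked. Buffered TBAF (or HF·pyridine) then removes all three silyl groups and the route is rejoined at 17.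

Step 2. The very bulky trithio carbanion may add sluggishly or reversibly, or the crowded enolate may exchange a proton before it captures the aldehyde. The fallback sets out from furanone 4 and uses a vinyl group as the masked carbonyl, with the two C–C bonds made separately.
- Vinylmagnesium bromide with CuBr·SMe2 and TMSCl in THF at −78 °C should add anti to the menthyloxy group and give the vinyl lactone F5.
- LDA at −78 °C followed by aldehyde 2 should give the trans aldol adduct F6.
- LiAlH4 should give the triol F7.
- Catalytic CSA should close the oxolane to F8.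
- Ozonolysis (O3, CH2Cl2/MeOH, −78 °C; Me2S) should give the cis hydroxy aldehyde, which closes to the lactol F1, the same compound as in the fallback to step 7.
- TEMPO/PhI(OAc)2 should oxidise the lactol to the lactone, and the route is rejoined at 10.

Further compounds

F1 | step 7 | (1R,5R,6S)-6-[3-methoxy-4-(triisopropylsilyloxy)phenyl]-3,7-dioxabicyclo[3.3.0]octan-2-ol, anomers | OC1OC[C@@H]2[C@@H](c3ccc(O[Si](C(C)C)(C(C)C)C(C)C)c(OC)c3)OC[C@@H]21
F2 | step 7 | [(2S,3R,4R)-3-(hydroxymethyl)-2-(3-methoxy-4-triisopropylsilyloxyphenyl)oxolan-4-yl][4-(tert-butyldimethylsilyloxy)-3,5-dimethoxyphenyl]methanol, carbinol epimers | COc1cc([C@H]2OC[C@H](C(O)c3cc(OC)c(O[Si](C)(C)C(C)(C)C)c(OC)c3)[C@@H]2CO)ccc1O[Si](C(C)C)(C(C)C)C(C)C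
F3 | step 8 | [(2S,3R,4R)-3-(tert-butyldimethylsilyloxymethyl)-2-(3-methoxy-4-triisopropylsilyloxyphenyl)oxolan-4-yl][4-(tert-butyldimethylsilyloxy)-3,5-dimethoxyphenyl]methanone | COc1cc([C@H]2OC[C@H](C(=O)c3cc(OC)c(O[Si](C)(C)C(C)(C)C)c(OC)c3)[C@@H]2CO[Si](C)(C)C(C)(C)C)ccc1O[Si](C(C)C)(C(C)C)C(C)C
F4 | step 8 | [(2S,3R,4S)-3-(tert-butyldimethylsilyloxymethyl)-2-(3-methoxy-4-triisopropylsilyloxyphenyl)oxolan-4-yl][4-(tert-butyldimethylsilyloxy)-3,5-dimethoxyphenyl]methanone | COc1cc([C@H]2OC[C@@H](C(=O)c3cc(OC)c(O[Si](C)(C)C(C)(C)C)c(OC)c3)[C@@H]2CO[Si](C)(C)C(C)(C)C)ccc1O[Si](C(C)C)(C(C)C)C(C)C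
F5 | step 2 | (4S,5R)-4-ethenyl-5-[(1R,2S,5R)-menthyloxy]oxolan-2-one | O=C1C[C@@H](C=C)[C@H](O[C@@H]2C[C@H](C)CC[C@H]2C(C)C)O1
F6 | step 2 | (3S,4R,5R)-4-ethenyl-3-{hydroxy[3-methoxy-4-(triisopropylsilyloxy)phenyl]methyl}-5-[(1R,2S,5R)-menthyloxy]oxolan-2-one, carbinol epimers | O=C1[C@H](C(O)c2ccc(O[Si](C(C)C)(C(C)C)C(C)C)c(OC)c2)[C@@H](C=C)[C@H](O[C@@H]3C[C@H](C)CC[C@H]3C(C)C)O1
F7 | step 2 | (2R,3R)-3-ethenyl-2-{hydroxy[3-methoxy-4-(triisopropylsilyloxy)phenyl]methyl}butane-1,4-diol, carbinol epimers | OC[C@H](C(O)c1ccc(O[Si](C(C)C)(C(C)C)C(C)C)c(OC)c1)[C@@H](C=C)CO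
F8 | step 2 | {(2S,3R,4R)-4-ethenyl-2-[3-methoxy-4-(triisopropylsilyloxy)phenyl]oxolan-3-yl}methanol | OC[C@@H]1[C@@H](c2ccc(O[Si](C(C)C)(C(C)C)C(C)C)c(OC)c2)OC[C@@H]1C=C
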